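The easy step is the tail of the blue run: between 6.00 d and 10.0 d target reads 27.1 % and 27.4 %, while over-reaction product climbs from 23.1 % to 48.9 %. Its rise per day, divided by the mean target, gives a first-order loss constant of 0.237 d⁻¹ at 95 °C.

| flask | substrate | partner | free catalyst | second catalyst | temperature | remark | time |
|---|---|---|---|---|---|---|---|
| blue | 34 mM | 68 mM | 0.65 mM | 0.17 mM | 95 °C | run made earlier |  |
| teal | 34 mM | 34 mM | 0.65 mM | 0.17 mM | 106 °C | run made earlier |  |
| ochre | 34 mM | 140 mM | 0.65 mM | 0.17 mM | 95 °C | run made earlier |  |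
| Tuesday's | 34 mM | 68.0 mM (fed, over 10 d) | 0.65 mM | 0.17 mM | 100 °C | all else is in the flask from the start; the feed brings no volume worth counting | 15 d |
| Sunday's | 34 mM | 68.0 mM (in portions, 3, over 10 d) | 0.65 mM | 0.17 mM | 100 °C | first portion at the start, last at 10 d | 15 d |
| Saturday's | 34 mM | 68.0 mM (fed, over 2.5 d) | 0.65 mM | 0.17 mM | 100 °C | all else is in the flask from the start; the feed brings no volume worth counting | 15 d |
| Monday's | 34 mM (fed, over 10 d) | 68.0 mM | 0.65 mM | 0.17 mM |  | the addition at 60 °C, then warmed to 100 °C; the feed brings no volume worth counting | 15 d |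
| Friday's | 34 mM | 68.0 mM | 0.65 mM | 0.17 mM |  | everything together at the start at 60 °C, warmed to 100 °C at 10 d | 15 d |
| Thursday's | 34 mM | 68.0 mM | 0.65 mM | 0.17 mM | 100 °C | everything together at the start | 15 d |

- blue (time / d: target / %, over-reaction product / %, substrate / %): 0.625: 2.5, 0, 77.8; 1.04: 5.7, 1.4, 65.8; 1.67: 10.7, 1.6, 51.8; 2.50: 16.5, 4.3, 37.2; 4.00: 22.5, 11.0, 21.2; 6.00: 27.1, 23.1, 10.1; 10.0: 27.4, 48.9, 1.8
- teal (time / d: target / %, over-reaction product / %, substrate / %): 1.25: 7.0, 3.9, 33.1; 2.50: 10.1, 11.6, 11.4; 4.00: 11.4, 23.3, 3.3; 5.00: 11.4, 30.2, 0.8; 6.00: 9.9, 37.8, 1.5; 8.00: 8.2, 51.0, 0; 10.0: 6.6, 60.9, 0.5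
- ochre (time / d: target / %, over-reaction product / %, substrate / %): 0.500: 4.4, 0.3, 83.1; 1.25: 12.8, 2.2, 61.7; 2.50: 25.0, 7.8, 37.2; 4.00: 35.4, 17.9, 20.2; 5.00: 38.9, 27.6, 14.0; 8.00: 37.1, 55.6, 4.4; 10.0: 27.8, 70.1, 2.7

(standard deviation of a reading: 0.5 percentage points)

- the flask with the highest share of target in target plus over-reaction product ("all alike" if they lie within 1.5 percentage points) (Tuesday's / Sunday's / Saturday's / Monday's / Friday's / Thursday's / all alike)
- share of target in target plus over-reaction product at the end, Tuesday's
- share of target in target plus over-reaction product at the end, Sunday's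
- share of target in target plus over-reaction product at the end, Saturday's
- share of target in target plus over-reaction product at the end, Monday's
- share of target in target plus over-reaction product at the end, Friday's
- share of target in target plus over-reaction product at the end, Thursday's



The same reading on ochre, with [partner] at 140 mM instead of 68 mM, gives 0.246 d⁻¹, so I freeze this constant against [partner]. Teal reads 0.682 d⁻¹ at 106 °C. Interpolating ln k in temperature gives 0.383 d⁻¹, the frozen loss constant of target at 100 °C.

My view is the clock. If target is made at an even pace over a hot time h, its share of target plus over-reaction product (the selectivity to target) is one minus exp(−k·h), divided by k·h, whatever amount is made. The same slope puts the constant at 60 °C at 0.00815 d⁻¹, far less than the hot value, so I count hot time from the warming. Monday's and Friday's then have 5.00 d hot, which gives 44.5 %. For Tuesday's and Sunday's, with the making taken as spread over 15 d, I reckon 17.4 %. Saturday's and Thursday's should make target early, so I put them below that.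

My colleague holds the partner view: at 2.50 d ochre reads 25.0 % target against blue's 16.5 %, a factor of 1.52, so Thursday's, with the whole of the partner in from the start, should beat every feed. I answer with the share at 4.00 d: blue 67.2 %, ochre 66.4 %.

The forecast sides with the clock, saying “the share depends on how late the target forms”, but its numbers are not mine. It names Monday's: Monday's 41 %, Friday's 40 %, Sunday's 17 %, Tuesday's 16 %, Saturday's 6.5 %, Thursday's 5 %.

The simulation gives Monday's, highest at 41.5 %, then Friday's 40.0 %, Sunday's 18.4 %, Tuesday's 18.0 %, Saturday's 5.42 %, and Thursday's lowest at 3.93 %.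

    target → over-reaction product (k = 0.0162 h⁻¹, Ea = 117 kJ mol⁻¹)
    substrate + free catalyst → free catalyst + open intermediate (k = 36.5 M⁻¹ h⁻¹, Ea = 86.0 kJ mol⁻¹)
    second catalyst + open intermediate ⇌ catalyst intermediate (K = 9300 M⁻¹, k = 495 M⁻¹ h⁻¹, Ea = 48.0 kJ mol⁻¹, ΔH = −53.0 kJ mol⁻¹)
    partner + catalyst intermediate → second catalyst + target (k = 19.7 M⁻¹ h⁻¹, Ea = 74.0 kJ mol⁻¹)
    (constants at 100 °C)

Monday's lies 3 percentage points under the even-pace share from 0.383 d⁻¹. At 15.0 d Monday's flask still holds 35.4 % as open intermediate, which the share does not count; the share rests on 24.5 % target against 34.4 % over-reaction product. The partner view keeps its ground in the amount of target during the making, as ochre's 35.4 % against blue's 22.5 % at 4.00 d reads, but not in the share. Thursday's flask with [partner] cut to 17 mM gets the same reckoning: 0.383 d⁻¹ over 15 d gives 17.4 % at an even pace. That neighbour ends with 3.93 % target, 30.5 % over-reaction product and 65.0 % open intermediate, a share of 11.4 %.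

(The readings were computed from invented constants; noise was put on by code.)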